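Count the added ligand against the enzyme before anything else.

the same everywhere: enzyme 0.05 mol%
- alder: starting material 0.10 M; added ligand 0.28 mM; run made earlier
- birch: starting material 0.40 M; added ligand 0.28 mM; run made earlier
- elm: starting material 0.20 M; added ligand 0.42 mM; run made earlier
- flask: starting material 0.20 M; added ligand 0.28 mM

| run | time / h | target / % | starting material / % |
|---|---|---|---|
| alder | 1.50 | 2 | 97 |
| alder | 5.00 | 10 | 91 |
| alder | 8.00 | 13 | 85 |
| alder | 12.0 | 17 | 83 |
| alder | 20.0 | 31 | 71 |
| alder | 25.0 | 39 | 59 |
| birch | 2.00 | 5 | 94 |
| birch | 3.00 | 8 | 93 |
| birch | 5.00 | 12 | 89 |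
| birch | 8.00 | 15 | 81 |
| birch | 15.0 | 37 | 64 |
| birch | 25.0 | 71 | 28 |
| elm | 5.00 | 4 | 93 |
| elm | 10.0 | 9 | 88 |
| elm | 15.0 | 16 | 84 |
| elm | 20.0 | 22 | 78 |
| elm | 25.0 | 30 | 71 |

(each reading ± 2 percentage points)

- factor on the rate of making target when 10 % of the starting material are converted if enzyme is charged twice over
- factor on the rate when 10 % of the starting material are converted if enzyme is charged at 0.01 mol% instead



Target grows roughly in step with time in these runs, so I freeze the split of the enzyme and suppose that ligand holds enzyme tightly, one to one. Then one number carries the flask, 1.80: the spare ligand per enzyme, that is, ligand charged less enzyme charged, over enzyme charged. By mass action, unbound enzyme over bound goes as one over the spare ligand, and bound enzyme is nearly the enzyme charge, so that charge cancels and unbound enzyme goes as one over this number.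

Is one number enough? Not across runs: the alder run, at 4.60, has more spare ligand per enzyme than the elm run, at 3.20, yet after 25.0 h alder reads more target, 39 % against 30 %. These two runs differ in starting charge as well as in ligand, so I use the number only between flasks of equal starting charge, which both questions keep.

At equal fractions converted, I take the rate to go with the unbound enzyme. Doubling the enzyme brings the number to 0.400, so my factor on the rate is 4.50. Loading 0.01 mol% brings it to 13.0, so my factor is 0.138. I trust the first less, since the spare ligand there is smaller and strains the assumption of tight binding.

The forecast, working from turnover against “ligand left after 1:1 binding”, gives 2.8 (2 to 3.8) and 0.15 (0.09 to 0.21).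

The flask gives 3.47 on doubling and 0.145 at the lower loading.

    enzyme + added ligand ⇌ idle complex, settled at all times (K = 79000 M⁻¹)
    starting material + enzyme → target + enzyme, rate k2*[starting material]*[enzyme]/(1 + ([starting material]/Km2) + ([starting material]/Ksi2)^2) (0.280 M, 0.120 M, k = 3.70 M⁻¹ s⁻¹)

My doubled figure of 4.50 is higher than the flask's 3.47. In the flask, unbound enzyme stands at 6.36 % of its charge and the idle complex, an off-cycle form, at 93.6 %, with the same shares at 2.00 h and at 200 h. Elm's spare ligand over the flask's is 1.78, and the flask's 40.2 % target after 20.0 h over elm's reading of 22 % at that time is 1.83. At the lower loading, the number gives 0.138 and the flask 0.145.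

The earlier runs and the new flask are simulated for substances that don't exist, and the scatter is random.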